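**Retrosynthetic overview**
1. Target ⇒ allylic monoalkyl diazene. Retro-ene loss of N2 moves the C–N stereocentre onto the methyl-bearing carbon and sets the E-alkene, so the key bond is a traceless C–N bond, made enantioselectively on a racemic 1,3-diaryl-3-methylallyl alcohol.
2. Allylic alcohol ⇒ β-methylchalcone-type enone (1,2-reduction) ⇒ self-aldol condensation of two molecules of 6-acetyl-7-methoxy-2,2-dimethylchromene.
3. Acetylchromene ⇒ 7-methoxy-2,2-dimethylchromene (Friedel–Crafts acetylation) ⇒ 3-methoxyphenol + 3-methylbut-2-enal.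
4. Ring order: both pyran rings are made once, on the monomer, in step 1 (oxa-6π closure). No ring is formed later.

Assumption: the SMILES encodes the (1E,3S) isomer (aryl > alkenyl > methyl > H at the stereocentre); NBSH and the chiral acid are bought reagents.

**Route**

Step 1
Reactants: 1 3-methoxyphenol; 2 3-methylbut-2-enal
Product: 5 7-methoxy-2,2-dimethyl-2H-chromene, via benzodioxaborin 3 (not isolated), via ortho-quinone methide 4 (not isolated)
Conditions: PhB(OH)2 (1.0 equiv, recovered), AcOH (cat.), toluene, reflux, Dean–Stark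
Reagents that add atoms: none
Why: Phenylboronic-acid-templated ortho-hydroxyalkylation gives 3, which fragments to 4 and closes by oxa-6π electrocyclisation (formal [3+3] chromene annulation); attack at the unhindered position para to OMe gives the 7-methoxy isomer.

Step 2
Reactants: 5 7-methoxy-2,2-dimethyl-2H-chromene
Product: 6 1-(7-methoxy-2,2-dimethyl-2H-chromen-6-yl)ethan-1-one
Conditions: Ac2O (1.5 equiv), Sc(OTf)3 (5 mol %), MeNO2, 0 → 23 °C
Reagents that add atoms: acetic anhydride, CC(=O)OC(C)=O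
Why: Friedel–Crafts acylation goes to C6 (para to the ring oxygen, ortho to OMe; C8 is flanked by two oxygens and C5 is meta to both), and a catalytic triflate Lewis acid is mild enough for the acid-sensitive chromene.

Step 3
Reactants: 6 1-(7-methoxy-2,2-dimethyl-2H-chromen-6-yl)ethan-1-one (2 equiv)
Product: 8 (2E)-1,3-bis(7-methoxy-2,2-dimethyl-2H-chromen-6-yl)but-2-en-1-one, via aldol adduct 7 (not isolated)
Conditions: Al(OtBu)3 (0.6 equiv), xylene, 135 °C, t-BuOH distilled off
Reagents that add atoms: none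
Why: Aluminium-enolate aldol addition of one ketone to a second, then elimination (dypnone-type self-condensation); the conjugated E isomer is the thermodynamic product, and tert-butoxide cannot act as a Meerwein–Ponndorf hydride donor.

Step 4
Reactants: 8 (2E)-1,3-bis(7-methoxy-2,2-dimethyl-2H-chromen-6-yl)but-2-en-1-one
Product: 9 rac-(2E)-1,3-bis(7-methoxy-2,2-dimethyl-2H-chromen-6-yl)but-2-en-1-ol
Conditions: i-Bu2AlH (1.2 equiv), toluene, −78 °C; aq. potassium sodium tartrate; used crude
Reagents that add atoms: none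
Why: i-Bu2AlH gives clean 1,2-reduction of the β,β-disubstituted enone, and the neutral tartrate work-up protects the easily ionised allylic alcohol.

Step 5
Reactants: 9 rac-(2E)-1,3-bis(7-methoxy-2,2-dimethyl-2H-chromen-6-yl)but-2-en-1-ol
Product: 13 6,6'-[(1E,3S)-but-1-ene-1,3-diyl]bis(7-methoxy-2,2-dimethyl-2H-chromene), via allyl cation 10 (not isolated), via allylic sulfonohydrazide 11 (not isolated), via allylic diazene 12 (not isolated)
Conditions: 2-nitrobenzenesulfonohydrazide (NBSH, 1.3 equiv), N-triflyl phosphoramide of 3,3'-bis(2,4,6-triisopropylphenyl)-1,1'-bi-2-naphthol (5 mol %, the enantiomer that gives (S)-11), 4 Å MS, CH2Cl2 (5% THF), −45 °C; then Et3N (3 equiv), −45 → 23 °C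
Reagents that add atoms: none
Why: Proposed new method: enantioconvergent chiral-Brønsted-acid-catalysed SN1 allylic C–N bond formation with a sulfonyl hydrazide as a traceless nucleophile. The acid ionises the doubly activated alcohol 9 to the planar W-shaped cation 10, held as a contact ion pair with the chiral phosphoramide anion, which hydrogen-bonds NBSH and delivers its terminal nitrogen to one face of the less hindered CH terminus to give (S)-11. Et3N then neutralises the acid, 11 loses 2-nitrobenzenesulfinate to give diazene 12, and 12 loses N2 in a suprafacial retro-ene shift through the conformer with the C1–H inside (A(1,3) strain against the cis methyl), so the hydrogen lands on C3 on the face the nitrogen occupied. By this analysis (S,E)-12 gives the 3S stereocentre and the E-styrene. Closest known reaction types: chiral phosphoric acid/phosphoramide-catalysed asymmetric amination of 1,3-diarylallyl alcohols with sulfonamides, and the Mitsunobu/NBSH reductive 1,3-transposition of allylic alcohols through allylic diazenes.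

**Compound list**
1 | 3-methoxyphenol | COc1cccc(O)c1 | starting material
2 | 3-methylbut-2-enal | CC(C)=CC=O | starting material
3 | rac-7-methoxy-4-(2-methylprop-1-en-1-yl)-2-phenyl-4H-1,3,2-benzodioxaborinine | COc1ccc2C(C=C(C)C)OB(c3ccccc3)Oc2c1 | intermediate (not isolated)
4 | (6Z)-3-methoxy-6-(3-methylbut-2-en-1-ylidene)cyclohexa-2,4-dien-1-one | COC1=CC(=O)/C(=C\C=C(C)C)C=C1 | intermediate (not isolated)
5 | 7-methoxy-2,2-dimethyl-2H-chromene | COc1ccc2C=CC(C)(C)Oc2c1 | intermediate
6 | 1-(7-methoxy-2,2-dimethyl-2H-chromen-6-yl)ethan-1-one | COc1cc2OC(C)(C)C=Cc2cc1C(C)=O | intermediate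
7 | rac-3-hydroxy-1,3-bis(7-methoxy-2,2-dimethyl-2H-chromen-6-yl)butan-1-one (present as its aluminium alkoxide) | COc1cc2OC(C)(C)C=Cc2cc1C(=O)CC(C)(O)c1cc2C=CC(C)(C)Oc2cc1OC | intermediate (not isolated)
8 | (2E)-1,3-bis(7-methoxy-2,2-dimethyl-2H-chromen-6-yl)but-2-en-1-one | COc1cc2OC(C)(C)C=Cc2cc1C(=O)/C=C(\C)c1cc2C=CC(C)(C)Oc2cc1OC | intermediate
9 | rac-(2E)-1,3-bis(7-methoxy-2,2-dimethyl-2H-chromen-6-yl)but-2-en-1-ol | COc1cc2OC(C)(C)C=Cc2cc1C(O)/C=C(\C)c1cc2C=CC(C)(C)Oc2cc1OC | intermediate
10 | (2E)-1,3-bis(7-methoxy-2,2-dimethyl-2H-chromen-6-yl)but-2-en-1-ylium (ion pair with the chiral phosphoramide anion) | COc1cc2OC(C)(C)C=Cc2cc1[CH+]/C=C(\C)c1cc2C=CC(C)(C)Oc2cc1OC | intermediate (not isolated)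
11 | N'-[(1S,2E)-1,3-bis(7-methoxy-2,2-dimethyl-2H-chromen-6-yl)but-2-en-1-yl]-2-nitrobenzenesulfonohydrazide | COc1cc2OC(C)(C)C=Cc2cc1[C@@H](NNS(=O)(=O)c1ccccc1[N+](=O)[O-])/C=C(\C)c1cc2C=CC(C)(C)Oc2cc1OC | intermediate (not isolated)
12 | [(1S,2E)-1,3-bis(7-methoxy-2,2-dimethyl-2H-chromen-6-yl)but-2-en-1-yl]diazene | COc1cc2OC(C)(C)C=Cc2cc1[C@@H](N=N)/C=C(\C)c1cc2C=CC(C)(C)Oc2cc1OC | intermediate (not isolated)
13 | 6,6'-[(1E,3S)-but-1-ene-1,3-diyl]bis(7-methoxy-2,2-dimethyl-2H-chromene) (CNP0212142.1) | COc1cc2c(cc1/C=C/[C@H](C)c1cc3c(cc1OC)OC(C)(C)C=C3)C=CC(C)(C)O2 | target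

**Step count**
Total steps: 5. Longest linear sequence: 5.

**Three steps most likely to fail**

Step 5 (the proposed new step). Risks:
- The sense and level of enantioselection cannot be predicted; both enantiomers of the catalyst are to be tried.
- Cation 10 can lose a methyl proton to give the 1,3-diene.
- Nitrogen can attack the tertiary terminus.
- 11 can re-ionise before the base is added.

The ee is read by chiral HPLC on 13. Fallback with known chemistry, setting out from enone 8 and coming back at diazene 12 (and so at 13): CBS reduction of 8 with (S)-1-methyl-3,3-diphenyltetrahydro-1H,3H-pyrrolo[1,2-c][1,3,2]oxazaborole (20 mol %) and catecholborane in toluene at −78 °C gives (1R,2E)-1,3-bis(7-methoxy-2,2-dimethyl-2H-chromen-6-yl)but-2-en-1-ol F1. The aryl group is taken as the large group; the sense is confirmed by Mosher ester analysis and the (R)-catalyst is used if it is reversed. Mitsunobu displacement with NBSH (PPh3, diethyl azodicarboxylate, N-methylmorpholine, −30 °C) inverts C1 and gives 1-[(1S,2E)-1,3-bis(7-methoxy-2,2-dimethyl-2H-chromen-6-yl)but-2-en-1-yl]-1-(2-nitrophenylsulfonyl)hydrazine F2. On warming to 23 °C, F2 loses the sulfinic acid to give the same diazene 12, which loses N2 to give 13.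

Step 3 (self-condensation). The ortho-methoxy, electron-rich ketone is a poor electrophile, so conversion may stall or give E/Z mixtures. Fallback, setting out from chromene 5 and coming back at enone 8: iodination of 5 at C6 (N-iodosuccinimide, MeCN, 0 °C) gives 6-iodo-7-methoxy-2,2-dimethyl-2H-chromene F3. Friedel–Crafts acylation of a second portion of 5 with (E)-but-2-enoic anhydride (Sc(OTf)3 cat., MeNO2) gives (2E)-1-(7-methoxy-2,2-dimethyl-2H-chromen-6-yl)but-2-en-1-one F4. Mizoroki–Heck coupling of F3 with F4 (Pd(OAc)2, P(o-tol)3, Et3N, DMF, 100 °C) places the aryl group on the methyl-bearing β-carbon and gives (E)-8.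

Step 2 (Friedel–Crafts acetylation). The chromene double bond may oligomerise or be acylated under Lewis acid. Fallback, setting out from 5 and coming back at 6: Vilsmeier–Haack formylation (POCl3, DMF, 0 → 50 °C) proceeds through N-[(7-methoxy-2,2-dimethyl-2H-chromen-6-yl)methylidene]-N-methylmethanaminium chloride F5, which aqueous NaOAc hydrolyses to 7-methoxy-2,2-dimethyl-2H-chromene-6-carbaldehyde F6. MeMgBr (THF, 0 °C) gives rac-1-(7-methoxy-2,2-dimethyl-2H-chromen-6-yl)ethan-1-ol F7, and MnO2 (CH2Cl2, 23 °C) oxidises it to 6.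

**Further compounds**
F1 | step 5 | (1R,2E)-1,3-bis(7-methoxy-2,2-dimethyl-2H-chromen-6-yl)but-2-en-1-ol | COc1cc2OC(C)(C)C=Cc2cc1[C@H](O)/C=C(\C)c1cc2C=CC(C)(C)Oc2cc1OC
F2 | step 5 | 1-[(1S,2E)-1,3-bis(7-methoxy-2,2-dimethyl-2H-chromen-6-yl)but-2-en-1-yl]-1-(2-nitrophenylsulfonyl)hydrazine | COc1cc2OC(C)(C)C=Cc2cc1[C@@H](N(N)S(=O)(=O)c1ccccc1[N+](=O)[O-])/C=C(\C)c1cc2C=CC(C)(C)Oc2cc1OC
F3 | step 3 | 6-iodo-7-methoxy-2,2-dimethyl-2H-chromene | COc1cc2OC(C)(C)C=Cc2cc1I
F4 | step 3 | (2E)-1-(7-methoxy-2,2-dimethyl-2H-chromen-6-yl)but-2-en-1-one | COc1cc2OC(C)(C)C=Cc2cc1C(=O)/C=C/C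
F5 | step 2 | N-[(7-methoxy-2,2-dimethyl-2H-chromen-6-yl)methylidene]-N-methylmethanaminium chloride | COc1cc2OC(C)(C)C=Cc2cc1C=[N+](C)C.[Cl-]
F6 | step 2 | 7-methoxy-2,2-dimethyl-2H-chromene-6-carbaldehyde | COc1cc2OC(C)(C)C=Cc2cc1C=O
F7 | step 2 | rac-1-(7-methoxy-2,2-dimethyl-2H-chromen-6-yl)ethan-1-ol | COc1cc2OC(C)(C)C=Cc2cc1C(C)O
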